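The three naphthalene units are numbered as 8-methoxynaphthalen-1-ol (A and C terminal, B central). The oxygenated ring of unit B is cut between carbons 1 and 2 and between carbons 3 and 4. Carbon 1 (a carbonyl) and carbon 4 (a methine bonded to carbon 2 of unit A) sit on the two adjacent ring-fusion carbons of the methoxybenzene half of B, so they are stored as a fused cyclobutenone; carbons 2 and 3 arrive as a 1-arylvinyllithium attached to carbon 4 of unit C. In one operation the key step adds the vinyllithium, opens the four-membered ring and closes the six-membered ring, converting a racemic 8-naphthyl-5-methoxybenzocyclobutenone into the 2,4-diaryl-8-methoxy-1-tetralone; aromatisation and MOM removal finish.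

Key step: step 14

Remark: the target has no stereocentre and each biaryl axis has only one ortho oxygen beside a peri hydrogen, so the axes are taken as freely rotating and all intermediates are carried racemic.

Step 1
Reactants: 1 naphthalene-1,8-diol
Product: 2 8-methoxynaphthalen-1-ol
Conditions: MeI (1.05 equiv), K2CO3 (1.1 equiv), acetone, reflux
Reagents that add atoms: iodomethane, CI
Why: Williamson etherification should stop after one methylation because the first phenoxide is the more acidic, hydrogen-bond-stabilised one and the remaining hydroxyl of 2 is tied up in a hydrogen bond to the new methoxy group.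

Step 2
Reactants: 2 8-methoxynaphthalen-1-ol
Product: 3 1-methoxy-8-(methoxymethoxy)naphthalene
Conditions: NaH, MOMCl, THF/DMF, 0 °C to rt
Reagents that add atoms: chloromethyl methyl ether, COCCl
Why: O-alkylation of the sodium naphthoxide (Williamson type) installs an acetal that directs the next lithiation and is removable with acid at the end.

Step 3
Reactants: 3 1-methoxy-8-(methoxymethoxy)naphthalene
Product: 5 2-bromo-8-methoxy-1-(methoxymethoxy)naphthalene, via aryllithium 4 (not isolated)
Conditions: n-BuLi, TMEDA, Et2O, 0 °C; BrCH2CH2Br, −78 °C to rt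
Reagents that add atoms: 1,2-dibromoethane, BrCCBr
Why: Directed ortho-metalation, in which the chelating OMOM group is a stronger director than OMe and has carbon 2 as its only free ortho position, followed by bromine transfer from 1,2-dibromoethane to the aryllithium.

Step 4
Reactants: 5 2-bromo-8-methoxy-1-(methoxymethoxy)naphthalene; 6 (2-ethoxy-2-oxoethyl)zinc bromide, BrZnCH2CO2Et (commercial solution)
Product: 7 ethyl 2-[8-methoxy-1-(methoxymethoxy)naphthalen-2-yl]acetate
Conditions: Pd2(dba)3 (2.5 mol%), XPhos (10 mol%), THF, 65 °C
Reagents that add atoms: none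
Why: Negishi-type cross-coupling of a Reformatsky zinc enolate with an aryl bromide under zerovalent palladium catalysis forms the aryl–CH2 bond directly and leaves the MOM acetal untouched.

Step 5
Reactants: 7 ethyl 2-[8-methoxy-1-(methoxymethoxy)naphthalen-2-yl]acetate
Product: 8 tert-butyl({1-ethoxy-2-[8-methoxy-1-(methoxymethoxy)naphthalen-2-yl]ethenyl}oxy)dimethylsilane (E/Z mixture)
Conditions: LiN(iPr)2, THF, −78 °C; TBSCl, DMPU, −78 °C to rt; non-aqueous work-up
Reagents that add atoms: tert-butyldimethylsilyl chloride, CC(C)(C)[Si](C)(C)Cl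
Why: Ester enolisation and O-silylation (silyl ketene acetal formation) give the electron-rich two-carbon partner for the aryne, and the double-bond geometry is irrelevant because the carbon it becomes is formed racemic in the cycloaddition.

Step 6
Reactants: 9 2-iodo-1,3-dimethoxybenzene
Product: 10 2-iodo-3-methoxyphenol
Conditions: BBr3 (1.0 equiv), CH2Cl2, −78 to 0 °C; H2O
Reagents that add atoms: none
Why: Lewis acid ether cleavage, in which one equivalent of BBr3 should remove one of the two equivalent methyl groups because the aryloxyborane formed is deactivated towards a second cleavage.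

Step 7
Reactants: 10 2-iodo-3-methoxyphenol
Product: 11 2-iodo-3-methoxyphenyl trifluoromethanesulfonate
Conditions: Tf2O, pyridine, CH2Cl2, 0 °C
Reagents that add atoms: trifluoromethanesulfonic anhydride, O=S(=O)(OS(=O)(=O)C(F)(F)F)C(F)(F)F
Why: O-sulfonylation of the phenol gives an ortho-iodoaryl triflate, a benzyne precursor that is triggered by iodine–lithium exchange at −78 °C.

Step 8
Reactants: 8 silyl ketene acetal of ester 7; 11 2-iodo-3-methoxyphenyl trifluoromethanesulfonate
Product: 14 5-methoxy-8-[8-methoxy-1-(methoxymethoxy)naphthalen-2-yl]bicyclo[4.2.0]octa-1,3,5-trien-7-one (racemic), via 3-methoxybenzyne 12 (not isolated), via silyl ethyl acetal 13 (not isolated)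
Conditions: 8, 11 (1.5 equiv), THF, −78 °C, slow addition of n-BuLi (1.5 equiv); crude 13: 46% aq. HF, MeCN, 0 °C
Reagents that add atoms: none
Why: Iodine–lithium exchange and loss of lithium triflate give benzyne 12, whose carbon meta to OMe is attacked by the nucleophilic carbon of 8 while the aryl anion beside OMe closes onto the oxocarbenium carbon (formal (2+2) cycloaddition of a ketene silyl acetal to an alkoxybenzyne), so the acetal carbon ends next to the methoxy group; fluoride-assisted hydrolysis of the mixed acetal at low acidity should spare the MOM ether, and the four-membered-ring methine is formed racemic.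

Step 9
Reactants: 1 naphthalene-1,8-diol
Product: 15 1,8-dimethoxynaphthalene
Conditions: NaH (2.5 equiv), MeI (3 equiv), DMF, 0 °C to rt
Reagents that add atoms: iodomethane, CI
Why: Exhaustive Williamson methylation with the stronger base gives the symmetric diether, so the following substitution has no choice between the two rings.

Step 10
Reactants: 15 1,8-dimethoxynaphthalene; 16 acetyl chloride
Product: 17 1-(4,5-dimethoxynaphthalen-1-yl)ethanone
Conditions: SnCl4, CH2Cl2, −20 to 0 °C
Reagents that add atoms: none
Why: Friedel–Crafts acylation occurs at the alpha position para to a methoxy group (carbon 4), the two rings being equivalent, and the mild Lewis acid SnCl4 avoids ether cleavage.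

Step 11
Reactants: 17 1-(4,5-dimethoxynaphthalen-1-yl)ethanone
Product: 18 1-(4-hydroxy-5-methoxynaphthalen-1-yl)ethanone
Conditions: NaSEt (1.5 equiv), DMF, 100 °C; dilute HCl work-up
Reagents that add atoms: none
Why: Nucleophilic demethylation by thiolate (bimolecular substitution at the methyl carbon) should select the methoxy group para to the acetyl group because its aryloxide is the better leaving group, and the phenoxide formed shields the molecule from a second cleavage.

Step 12
Reactants: 18 1-(4-hydroxy-5-methoxynaphthalen-1-yl)ethanone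
Product: 19 1-[5-methoxy-4-(methoxymethoxy)naphthalen-1-yl]ethanone
Conditions: MOMCl, iPr2NEt, CH2Cl2, 0 °C to rt
Reagents that add atoms: chloromethyl methyl ether, COCCl
Why: O-alkylation of the acidic para-acyl naphthol masks the hydroxyl as an acetal that is stable to organolithium reagents.

Step 13
Reactants: 19 1-[5-methoxy-4-(methoxymethoxy)naphthalen-1-yl]ethanone
Product: 20 (E)-N'-{1-[5-methoxy-4-(methoxymethoxy)naphthalen-1-yl]ethylidene}-2,4,6-triisopropylbenzenesulfonohydrazide
Conditions: 2,4,6-triisopropylbenzenesulfonohydrazide, cat. PPTS, THF, rt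
Reagents that add atoms: 2,4,6-triisopropylbenzenesulfonohydrazide, NNS(=O)(=O)c1c(C(C)C)cc(C(C)C)cc1C(C)C
Why: Condensation of the methyl ketone with the sulfonyl hydrazide gives the trisylhydrazone required for the Shapiro reaction, the hindered arenesulfonyl group preventing later lithiation of the sulfonyl ring (the C=N geometry is of no consequence).

Step 14
Reactants: 20 trisylhydrazone of ketone 19; 14 5-methoxy-8-[8-methoxy-1-(methoxymethoxy)naphthalen-2-yl]bicyclo[4.2.0]octa-1,3,5-trien-7-one
Product: 25 8-methoxy-2-[5-methoxy-4-(methoxymethoxy)naphthalen-1-yl]-4-[8-methoxy-1-(methoxymethoxy)naphthalen-2-yl]-3,4-dihydronaphthalen-1(2H)-one (racemic cis/trans mixture), via vinyllithium 21 (not isolated), via lithium cyclobutenoxide 22 (not isolated), via quinodimethane enolate 23 (not isolated), via lithium enolate 24 (not isolated)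
Conditions: 20, n-BuLi (2.1 equiv), THF, −78 to 0 °C; then 14 (0.7 equiv), −78 °C to rt; aq. NH4Cl
Reagents that add atoms: none
Why: Two equivalents of n-BuLi convert 20 into vinyllithium 21 (Shapiro reaction), which adds to the strained carbonyl of 14 anti to the naphthyl group (forming the bond between carbons 1 and 2 of unit B) instead of removing the four-membered-ring methine hydrogen, since that enolate would be an antiaromatic benzocyclobutadiene. On warming, alkoxide 22 undergoes oxyanion-accelerated conrotatory 4π opening in which the oxido group rotates outward, so the arylvinyl arm is turned inward and quinodimethane 23 results. The six-membered ring of unit B is then closed by a thermal disrotatory 6π electrocyclisation (forming the bond between carbons 3 and 4) that restores the benzene ring and gives enolate 24, protonated on work-up to 25. The closest known reaction type is the ring expansion of benzocyclobutenones to 1-tetralones on addition of alkenyllithiums. Carbon 4 of unit B is formed racemic in the closure and carbon 2 by unselective protonation of 24; neither is controlled because step 15 removes both. The selectivity needed is the outward rotation of the oxido group, an intrinsic donor effect of the substrate, and the methoxy group beside carbon 1, already fixed in 14; the naphthyl group cis to the oxido group is forced inward, which is where the steric risk lies.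

Step 15
Reactants: 25 2,4-diaryl-8-methoxy-1-tetralone from step 14
Product: 29 8-methoxy-2-[5-methoxy-4-(methoxymethoxy)naphthalen-1-yl]-4-[8-methoxy-1-(methoxymethoxy)naphthalen-2-yl]naphthalen-1-ol, via potassium enolate 26 (not isolated), via bromoketone 27 (not isolated), via dienone 28 (not isolated)
Conditions: KN(SiMe3)2 (1.05 equiv), THF, −78 °C; NBS (1.05 equiv), −78 °C; DBU, rt to 50 °C; aq. NH4Cl
Reagents that add atoms: none
Why: Carbon 2 of unit B is the only enolisable position, the potassium enolate 26 should be brominated at carbon faster than NBS attacks the electron-rich rings, DBU-mediated dehydrobromination of 27 gives dienone 28, and base-mediated tautomerisation through the doubly benzylic hydrogen at carbon 4 delivers the naphthol (alpha-halogenation–elimination aromatisation of a tetralone), erasing both stereocentres.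

Step 16
Reactants: 29 bis-MOM ether of the trimer
Product: 30 2-(4-hydroxy-5-methoxynaphthalen-1-yl)-4-(1-hydroxy-8-methoxynaphthalen-2-yl)-8-methoxynaphthalen-1-ol (target)
Conditions: 3 M HCl, MeOH/THF, 40 °C, argon
Reagents that add atoms: none
Why: Acid-catalysed acetal exchange with methanol removes both MOM groups while the three aryl methyl ethers are inert.

Compound list

1 | naphthalene-1,8-diol | Oc1cccc2cccc(O)c12 | starting material
2 | 8-methoxynaphthalen-1-ol | COc1cccc2cccc(O)c12 | intermediate
3 | 1-methoxy-8-(methoxymethoxy)naphthalene | COCOc1cccc2cccc(OC)c12 | intermediate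
4 | [8-methoxy-1-(methoxymethoxy)naphthalen-2-yl]lithium | [Li]c1ccc2cccc(OC)c2c1OCOC | intermediate (not isolated)
5 | 2-bromo-8-methoxy-1-(methoxymethoxy)naphthalene | Brc1ccc2cccc(OC)c2c1OCOC | intermediate
6 | (2-ethoxy-2-oxoethyl)zinc bromide | CCOC(=O)C[Zn]Br | starting material
7 | ethyl 2-[8-methoxy-1-(methoxymethoxy)naphthalen-2-yl]acetate | CCOC(=O)Cc1ccc2cccc(OC)c2c1OCOC | intermediate
8 | tert-butyl({1-ethoxy-2-[8-methoxy-1-(methoxymethoxy)naphthalen-2-yl]ethenyl}oxy)dimethylsilane, E/Z mixture | CCOC(O[Si](C)(C)C(C)(C)C)=Cc1ccc2cccc(OC)c2c1OCOC | intermediate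
9 | 2-iodo-1,3-dimethoxybenzene | COc1cccc(OC)c1I | starting material
10 | 2-iodo-3-methoxyphenol | COc1cccc(O)c1I | intermediate
11 | 2-iodo-3-methoxyphenyl trifluoromethanesulfonate | COc1cccc(OS(=O)(=O)C(F)(F)F)c1I | intermediate
12 | 3-methoxybenzyne | COC1=CC=CC#C1 | intermediate (not isolated)
13 | tert-butyl({7-ethoxy-5-methoxy-8-[8-methoxy-1-(methoxymethoxy)naphthalen-2-yl]bicyclo[4.2.0]octa-1,3,5-trien-7-yl}oxy)dimethylsilane, racemic diastereomer mixture | CCOC1(O[Si](C)(C)C(C)(C)C)C(c3ccc4cccc(OC)c4c3OCOC)c2cccc(OC)c12 | intermediate (not isolated)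
14 | 5-methoxy-8-[8-methoxy-1-(methoxymethoxy)naphthalen-2-yl]bicyclo[4.2.0]octa-1,3,5-trien-7-one, racemic, one enantiomer drawn | O=C1[C@H](c3ccc4cccc(OC)c4c3OCOC)c2cccc(OC)c12 | intermediate
15 | 1,8-dimethoxynaphthalene | COc1cccc2cccc(OC)c12 | intermediate
16 | acetyl chloride | CC(=O)Cl | starting material
17 | 1-(4,5-dimethoxynaphthalen-1-yl)ethanone | CC(=O)c1ccc(OC)c2c(OC)cccc12 | intermediate
18 | 1-(4-hydroxy-5-methoxynaphthalen-1-yl)ethanone | CC(=O)c1ccc(O)c2c(OC)cccc12 | intermediate
19 | 1-[5-methoxy-4-(methoxymethoxy)naphthalen-1-yl]ethanone | CC(=O)c1ccc(OCOC)c2c(OC)cccc12 | intermediate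
20 | (E)-N'-{1-[5-methoxy-4-(methoxymethoxy)naphthalen-1-yl]ethylidene}-2,4,6-triisopropylbenzenesulfonohydrazide | C/C(=N\NS(=O)(=O)c1c(C(C)C)cc(C(C)C)cc1C(C)C)c1ccc(OCOC)c2c(OC)cccc12 | intermediate
21 | {1-[5-methoxy-4-(methoxymethoxy)naphthalen-1-yl]ethenyl}lithium | [Li]C(=C)c1ccc(OCOC)c2c(OC)cccc12 | intermediate (not isolated)
22 | lithium 5-methoxy-7-{1-[5-methoxy-4-(methoxymethoxy)naphthalen-1-yl]ethenyl}-8-[8-methoxy-1-(methoxymethoxy)naphthalen-2-yl]bicyclo[4.2.0]octa-1,3,5-trien-7-olate, racemic, vinyl group trans to the naphthyl group | [Li]O[C@]1(C(=C)c4ccc(OCOC)c5c(OC)cccc45)[C@H](c3ccc6cccc(OC)c6c3OCOC)c2cccc(OC)c12 | intermediate (not isolated)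
23 | ortho-quinodimethane lithium dienolate, oxido group outward, arylvinyl and naphthyl groups inward | [Li]O/C(C(=C)c4ccc(OCOC)c5c(OC)cccc45)=C1\C(OC)=CC=C/C1=C/c3ccc6cccc(OC)c6c3OCOC | intermediate (not isolated)
24 | lithium 8-methoxy-2-[5-methoxy-4-(methoxymethoxy)naphthalen-1-yl]-4-[8-methoxy-1-(methoxymethoxy)naphthalen-2-yl]-3,4-dihydronaphthalen-1-olate, racemic, one enantiomer drawn | [Li]OC1=C(c4ccc(OCOC)c5c(OC)cccc45)C[C@H](c3ccc6cccc(OC)c6c3OCOC)c2cccc(OC)c12 | intermediate (not isolated)
25 | 8-methoxy-2-[5-methoxy-4-(methoxymethoxy)naphthalen-1-yl]-4-[8-methoxy-1-(methoxymethoxy)naphthalen-2-yl]-3,4-dihydronaphthalen-1(2H)-one, racemic, cis/trans mixture expected, cis isomer drawn | O=C1[C@H](c4ccc(OCOC)c5c(OC)cccc45)C[C@H](c3ccc6cccc(OC)c6c3OCOC)c2cccc(OC)c12 | intermediate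
26 | potassium 8-methoxy-2-[5-methoxy-4-(methoxymethoxy)naphthalen-1-yl]-4-[8-methoxy-1-(methoxymethoxy)naphthalen-2-yl]-3,4-dihydronaphthalen-1-olate, racemic, one enantiomer drawn | [K]OC1=C(c4ccc(OCOC)c5c(OC)cccc45)C[C@H](c3ccc6cccc(OC)c6c3OCOC)c2cccc(OC)c12 | intermediate (not isolated)
27 | 2-bromo-8-methoxy-2-[5-methoxy-4-(methoxymethoxy)naphthalen-1-yl]-4-[8-methoxy-1-(methoxymethoxy)naphthalen-2-yl]-3,4-dihydronaphthalen-1(2H)-one, racemic diastereomer mixture, isomer with the two aryl groups cis drawn | O=C1[C@](Br)(c4ccc(OCOC)c5c(OC)cccc45)C[C@H](c3ccc6cccc(OC)c6c3OCOC)c2cccc(OC)c12 | intermediate (not isolated)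
28 | 8-methoxy-2-[5-methoxy-4-(methoxymethoxy)naphthalen-1-yl]-4-[8-methoxy-1-(methoxymethoxy)naphthalen-2-yl]naphthalen-1(4H)-one, racemic, one enantiomer drawn | O=C1C(c4ccc(OCOC)c5c(OC)cccc45)=C[C@H](c3ccc6cccc(OC)c6c3OCOC)c2cccc(OC)c12 | intermediate (not isolated)
29 | 8-methoxy-2-[5-methoxy-4-(methoxymethoxy)naphthalen-1-yl]-4-[8-methoxy-1-(methoxymethoxy)naphthalen-2-yl]naphthalen-1-ol | Oc1c(c4ccc(OCOC)c5c(OC)cccc45)cc(c3ccc6cccc(OC)c6c3OCOC)c2cccc(OC)c12 | intermediate
30 | 2-(4-hydroxy-5-methoxynaphthalen-1-yl)-4-(1-hydroxy-8-methoxynaphthalen-2-yl)-8-methoxynaphthalen-1-ol | COc1cccc2ccc(-c3cc(-c4ccc(O)c5c(OC)cccc45)c(O)c4c(OC)cccc34)c(O)c12 | target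

Total step count: 16. Longest linear sequence: 9 steps (steps 1, 2, 3, 4, 5, 8, 14, 15, 16).

Steps most likely to fail

Step 14. The crowded quinodimethane, with the naphthyl group forced inward, may be protonated, reclose or suffer base-mediated proton transfer before the 6π closure, so that open-chain ketone or recovered material results instead of ring closure. The fallback sets out from 14 and 20 and comes back at 25. Vinyllithium 21 is generated as before and added to 14 at −78 °C, but the mixture is quenched at −78 °C with acetic acid so that the alkoxide is protonated before it can open. The tertiary alcohol 5-methoxy-7-{1-[5-methoxy-4-(methoxymethoxy)naphthalen-1-yl]ethenyl}-8-[8-methoxy-1-(methoxymethoxy)naphthalen-2-yl]bicyclo[4.2.0]octa-1,3,5-trien-7-ol F1 is isolated and heated in toluene at about 110 °C. Under these neutral conditions thermal conrotatory opening with the hydroxyl group outward, 6π closure and enol–ketone tautomerisation should give 25 without any strongly basic species present.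

Step 8. After the first carbon–carbon bond the hindered zwitterion may fail to close (the aryl anion being quenched to an open-chain arylated ester), or the unmasking with HF may cleave the MOM acetal or the strained ring. The fallback sets out from 7 and 11 and comes back at 14. Ester 7 is reduced with iBu2AlH in CH2Cl2 at −78 °C to 2-[8-methoxy-1-(methoxymethoxy)naphthalen-2-yl]acetaldehyde F2. Its lithium enolate (LiN(SiMe3)2, THF, −78 °C) is combined with benzyne 12, generated from 11 and n-BuLi at −78 °C, in an enolate–aryne (2+2) addition with the same polarity control, and the mixture is quenched cold with acetic acid to give 5-methoxy-8-[8-methoxy-1-(methoxymethoxy)naphthalen-2-yl]bicyclo[4.2.0]octa-1,3,5-trien-7-ol F3. Oxidation of F3 with Dess–Martin periodinane (NaHCO3, CH2Cl2) then gives 14, so that a smaller nucleophile is used and no acidic unmasking is needed.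

Step 15. Electrophilic bromine may attack the electron-rich naphthalene rings, or carbon bromination at the hindered tetrasubstituted enolate carbon may be too slow, so that aromatisation stalls or gives ring-brominated material. The fallback sets out from 25 and comes back at 29. The potassium enolate 26 formed with KN(SiMe3)2 is trapped with TMSCl to give the silyl enol ether {8-methoxy-2-[5-methoxy-4-(methoxymethoxy)naphthalen-1-yl]-4-[8-methoxy-1-(methoxymethoxy)naphthalen-2-yl]-3,4-dihydronaphthalen-1-yl}oxytrimethylsilane F4. Treatment of F4 with Pd(OAc)2 in MeCN (Saegusa–Ito oxidation) should give dienone 28, which tautomerises to 29, with no halogen source involved.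

Further compounds

F1 | step 14 | 5-methoxy-7-{1-[5-methoxy-4-(methoxymethoxy)naphthalen-1-yl]ethenyl}-8-[8-methoxy-1-(methoxymethoxy)naphthalen-2-yl]bicyclo[4.2.0]octa-1,3,5-trien-7-ol, racemic, vinyl group trans to the naphthyl group | O[C@]1(C(=C)c4ccc(OCOC)c5c(OC)cccc45)[C@H](c3ccc6cccc(OC)c6c3OCOC)c2cccc(OC)c12
F2 | step 8 | 2-[8-methoxy-1-(methoxymethoxy)naphthalen-2-yl]acetaldehyde | O=CCc1ccc2cccc(OC)c2c1OCOC
F3 | step 8 | 5-methoxy-8-[8-methoxy-1-(methoxymethoxy)naphthalen-2-yl]bicyclo[4.2.0]octa-1,3,5-trien-7-ol, racemic diastereomer mixture, trans isomer drawn | O[C@H]1[C@H](c3ccc4cccc(OC)c4c3OCOC)c2cccc(OC)c12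
F4 | step 15 | {8-methoxy-2-[5-methoxy-4-(methoxymethoxy)naphthalen-1-yl]-4-[8-methoxy-1-(methoxymethoxy)naphthalen-2-yl]-3,4-dihydronaphthalen-1-yl}oxytrimethylsilane, racemic, one enantiomer drawn | C[Si](C)(C)OC1=C(c4ccc(OCOC)c5c(OC)cccc45)C[C@H](c3ccc6cccc(OC)c6c3OCOC)c2cccc(OC)c12
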